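**Retrosynthetic overview**
- The furan ring is made last. O1–C2 and C3–C3a come from one acid-triggered [3,3] shift of an O-aryl ketoxime ether (the oxygen analogue of the Fischer indole synthesis), which joins the ring-A aryloxyamine to the chroman methyl ketone. The phloroglucinol ring is dearomatised in this key step, and the MOM groups are cleaved in the same pot.
- Ring A: phloroglucinol is converted to the Cs-symmetric 3,5-bis(MOM) phenol. Its single free oxygen first carries the prenyl group (aromatic Claisen to one of two equivalent ortho carbons, giving the 1,1-dimethylallyl group) and then the NH2 group. The only ortho C–H left dictates furan closure and places the side chain at C7.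
- Chroman half: 3,5-dihydroxyacetophenone → mono 1,1-dimethylpropargyl ether → propargyl Claisen/6π closure to the 2H-chromene (C–C bond ortho to the acetyl group) → hydrogenation.
- Ring order: pyran ring of the chroman first (fragment synthesis), furan ring in the final union step.

Assumption: the target has no stereocentre and no stereogenic double bond (it is achiral), so no stereocontrol is needed and all SMILES carry no stereo descriptors.

**Route**

Step 1
Reactants: 1 phloroglucinol (benzene-1,3,5-triol)
Product: 2 3,5-bis(methoxymethoxy)phenol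
Conditions: MOMCl (2.0 equiv), i-Pr2NEt (2.2 equiv), DMF, 0 → 23 °C
Reagents that add atoms: chloromethyl methyl ether (MOMCl), COCCl
Why: Statistical O-alkylation (MOM protection) of the C3-symmetric triphenol with two equivalents of the hard electrophile gives the Cs-symmetric bis-ether as the main fraction (mono-ether is recycled), leaving exactly one free OH as the handle for both later sigmatropic steps.

Step 2
Reactants: 2 3,5-bis(methoxymethoxy)phenol; 3 prenyl bromide (1-bromo-3-methylbut-2-ene)
Product: 4 1,3-bis(methoxymethoxy)-5-[(3-methylbut-2-en-1-yl)oxy]benzene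
Conditions: K2CO3, acetone, reflux
Reagents that add atoms: none
Why: Williamson ether synthesis; the single phenoxide is O-alkylated by the primary allylic bromide in acetone, where C-alkylation is negligible and MOM acetals are inert.

Step 3
Reactants: 4 1,3-bis(methoxymethoxy)-5-[(3-methylbut-2-en-1-yl)oxy]benzene
Product: 6 3,5-bis(methoxymethoxy)-2-(2-methylbut-3-en-2-yl)phenol, via ortho-dienone 5 (not isolated)
Conditions: PhNEt2, 190 °C, 2 h (sealed tube, Ar)
Reagents that add atoms: none
Why: Aromatic Claisen rearrangement; the [3,3] shift delivers the allyl unit with inversion to either of the two equivalent ortho carbons to give dienone 5, which enolises to the 1,1-dimethylallyl phenol, while the basic solvent and short heating limit the para (Cope) product and cyclisation to the dihydrobenzofuran.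

Step 4
Reactants: 6 3,5-bis(methoxymethoxy)-2-(2-methylbut-3-en-2-yl)phenol
Product: 7 O-[3,5-bis(methoxymethoxy)-2-(2-methylbut-3-en-2-yl)phenyl]hydroxylamine
Conditions: t-BuOK, DMF, 0 °C; then 2,4-(O2N)2C6H3ONH2, 0 → 23 °C
Reagents that add atoms: O-(2,4-dinitrophenyl)hydroxylamine, NOc1ccc([N+](=O)[O-])cc1[N+](=O)[O-]
Why: Electrophilic O-amination of a phenoxide; the potassium phenoxide attacks the nitrogen of the aminating reagent and expels 2,4-dinitrophenoxide, giving the aryloxyamine without touching the alkene or the acetals.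

Step 5
Reactants: 8 3,5-dihydroxyacetophenone (2 equiv, excess recovered); 9 3-chloro-3-methylbut-1-yne
Product: 10 1-{3-hydroxy-5-[(2-methylbut-3-yn-2-yl)oxy]phenyl}ethan-1-one
Conditions: DBU, CuCl2·2H2O (1 mol %), MeCN, 0 °C
Reagents that add atoms: none
Why: Copper-catalysed propargylic etherification of one of the two equivalent phenols by the tertiary propargylic chloride; the excess of diol keeps the bis-ether low.

Step 6
Reactants: 10 1-{3-hydroxy-5-[(2-methylbut-3-yn-2-yl)oxy]phenyl}ethan-1-one
Product: 13 1-(7-hydroxy-2,2-dimethyl-3,4-dihydro-2H-chromen-5-yl)ethan-1-one, via allenylphenol 11 (not isolated), via chromene 12 (not isolated)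
Conditions: DMF, 150 °C, 4 h; cool; H2 (1 atm), 10 % Pd/C, 23 °C
Reagents that add atoms: none
Why: Propargyl Claisen rearrangement followed by [1,5]-H shift and oxa-6π electrocyclisation gives the 2H-chromene, the [3,3] shift going to the carbon ortho to the acetyl group and para to the free OH (both meta substituents direct there), and catalytic hydrogenation in the same flask saturates the styrenic C3=C4 bond while the aryl ketone survives.

Step 7
Reactants: 7 O-[3,5-bis(methoxymethoxy)-2-(2-methylbut-3-en-2-yl)phenyl]hydroxylamine; 13 1-(7-hydroxy-2,2-dimethyl-3,4-dihydro-2H-chromen-5-yl)ethan-1-one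
Product: 17 2-(7-hydroxy-2,2-dimethyl-3,4-dihydro-2H-chromen-5-yl)-7-(2-methylbut-3-en-2-yl)-1-benzofuran-4,6-diol, via oxime ether 14 (not isolated), via dienone imine 15 (not isolated), via bis-MOM benzofuran 16 (not isolated)
Conditions: HCl (4 M in dioxane, 3 equiv), MeOH, 23 °C, 1 h; then 50 °C
Reagents that add atoms: none
Why: Oxime ether condensation, then acid-triggered [3,3]-sigmatropic rearrangement of the N-protonated ene-hydroxylamine tautomer (oxygen analogue of the Fischer indole synthesis), which can only engage the one free ortho carbon and dearomatises ring A to 15; re-aromatisation and ring closure with loss of ammonia give the 2-arylbenzofuran, and the same methanolic HCl cleaves both MOM acetals (MOM loss may overlap with the rearrangement without changing the product).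

**Compound list**

1 | phloroglucinol (benzene-1,3,5-triol) | Oc1cc(O)cc(O)c1 | starting material
2 | 3,5-bis(methoxymethoxy)phenol | COCOc1cc(O)cc(OCOC)c1 | intermediate
3 | prenyl bromide (1-bromo-3-methylbut-2-ene) | CC(C)=CCBr | starting material
4 | 1,3-bis(methoxymethoxy)-5-[(3-methylbut-2-en-1-yl)oxy]benzene | COCOc1cc(OCC=C(C)C)cc(OCOC)c1 | intermediate
5 | 3,5-bis(methoxymethoxy)-6-(2-methylbut-3-en-2-yl)cyclohexa-2,4-dien-1-one (racemic, not isolated) | O=C1C=C(OCOC)C=C(OCOC)C1C(C)(C)C=C | intermediate
6 | 3,5-bis(methoxymethoxy)-2-(2-methylbut-3-en-2-yl)phenol | C=CC(C)(C)c1c(O)cc(OCOC)cc1OCOC | intermediate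
7 | O-[3,5-bis(methoxymethoxy)-2-(2-methylbut-3-en-2-yl)phenyl]hydroxylamine | C=CC(C)(C)c1c(ON)cc(OCOC)cc1OCOC | intermediate
8 | 3,5-dihydroxyacetophenone | CC(=O)c1cc(O)cc(O)c1 | starting material
9 | 3-chloro-3-methylbut-1-yne | CC(C)(Cl)C#C | starting material
10 | 1-{3-hydroxy-5-[(2-methylbut-3-yn-2-yl)oxy]phenyl}ethan-1-one | CC(=O)c1cc(O)cc(OC(C)(C)C#C)c1 | intermediate
11 | 1-[3,5-dihydroxy-2-(3-methylbuta-1,2-dien-1-yl)phenyl]ethan-1-one (not isolated) | CC(=O)c1cc(O)cc(O)c1C=C=C(C)C | intermediate
12 | 1-(7-hydroxy-2,2-dimethyl-2H-chromen-5-yl)ethan-1-one (not isolated) | CC(=O)c1cc(O)cc2OC(C)(C)C=Cc12 | intermediate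
13 | 1-(7-hydroxy-2,2-dimethyl-3,4-dihydro-2H-chromen-5-yl)ethan-1-one | CC(=O)c1cc(O)cc2OC(C)(C)CCc12 | intermediate
14 | 1-(7-hydroxy-2,2-dimethylchroman-5-yl)ethan-1-one O-[3,5-bis(methoxymethoxy)-2-(2-methylbut-3-en-2-yl)phenyl]oxime (E/Z mixture, not isolated) | C=CC(C)(C)c1c(ON=C(C)c2cc(O)cc3OC(C)(C)CCc23)cc(OCOC)cc1OCOC | intermediate
15 | 6-[2-(7-hydroxy-2,2-dimethylchroman-5-yl)-2-iminoethyl]-3,5-bis(methoxymethoxy)-2-(2-methylbut-3-en-2-yl)cyclohexa-2,4-dien-1-one (racemic, N-protonated in the flask, not isolated) | O=C1C(C(C)(C)C=C)=C(OCOC)C=C(OCOC)C1CC(=N)c1cc(O)cc2OC(C)(C)CCc12 | intermediate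
16 | 5-[4,6-bis(methoxymethoxy)-7-(2-methylbut-3-en-2-yl)-1-benzofuran-2-yl]-2,2-dimethylchroman-7-ol (not isolated) | C=CC(C)(C)c1c(OCOC)cc(OCOC)c2cc(-c3cc(O)cc4c3CCC(C)(C)O4)oc12 | intermediate
17 | 2-(7-hydroxy-2,2-dimethyl-3,4-dihydro-2H-chromen-5-yl)-7-(2-methylbut-3-en-2-yl)-1-benzofuran-4,6-diol (CNP0300714.0) | C=CC(C)(C)c1c(O)cc(O)c2cc(-c3cc(O)cc4c3CCC(C)(C)O4)oc12 | target

**Step count and risk**

Total steps: 7. Longest linear sequence: 5 steps (steps 1, 2, 3, 4, 7; 1 → 2 → 4 → 6 → 7 → 17). The chroman ketone 13 is made in 2 steps (5, 6) and enters at step 7.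

The three steps most likely to fail:

Step 7 (key union). The electron-rich O-aryl oxime ether may suffer N–O cleavage back to the phenol instead of rearranging. The free phenol next to the 1,1-dimethylallyl group is also exposed to acid, which risks cyclisation or loss or shift of the allyl group. Fallback, setting out from 6 and using 13 unchanged: ortho-bromination (NBS, cat. i-Pr2NH, CH2Cl2, −78 °C) gives 2-bromo-3,5-bis(methoxymethoxy)-6-(2-methylbut-3-en-2-yl)phenol F4. Palladium-catalysed α-arylation of the enolate of 13 with F4 (Pd2dba3, bulky bisphosphine, excess NaOt-Bu, toluene, 80 °C) then gives 1-(7-hydroxy-2,2-dimethylchroman-5-yl)-2-[2-hydroxy-4,6-bis(methoxymethoxy)-3-(2-methylbut-3-en-2-yl)phenyl]ethan-1-one F5. Acid-mediated cyclodehydration of F5 with concurrent MOM cleavage (HCl, MeOH, 40 °C) comes back to the route at 17.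

Step 3 (Claisen). The product can go on to the para-prenyl isomer, the "abnormal" 1,2-dimethylallyl isomer or the cyclised 2,3,3-trimethyldihydrobenzofuran on prolonged heating. Fallback, setting out from 2: ortho-selective bromination (NBS, cat. i-Pr2NH, CH2Cl2, −78 °C) gives 2-bromo-3,5-bis(methoxymethoxy)phenol F1. A palladium-catalysed, ligand-controlled γ-selective (branched) Suzuki–Miyaura coupling of F1 with prenylboronic acid pinacol ester (K3PO4, THF/H2O) then forms the aryl–C(CH3)2CH=CH2 bond directly and comes back to the route at 6.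

Step 4 (O-amination). The phenoxide is hindered by the ortho quaternary carbon and is a strong C-nucleophile, so C-amination or SNAr on the dinitrophenyl ring may compete. Fallback, setting out from 6: Tf2O/pyridine gives 3,5-bis(methoxymethoxy)-2-(2-methylbut-3-en-2-yl)phenyl trifluoromethanesulfonate F2. Palladium-catalysed C–O coupling of F2 with ethyl acetohydroximate (bulky biarylphosphine, Cs2CO3, toluene, 65 °C) gives ethyl N-[3,5-bis(methoxymethoxy)-2-(2-methylbut-3-en-2-yl)phenoxy]ethanimidate F3; here the aryl–O bond is made by cross-coupling instead of the O–N bond by amination. Under the step-7 acid, F3 exchanges with ketone 13 and comes back to the route at 14.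

**Further compounds**

F1 | step 3 | 2-bromo-3,5-bis(methoxymethoxy)phenol | Oc1cc(OCOC)cc(OCOC)c1Br
F2 | step 4 | 3,5-bis(methoxymethoxy)-2-(2-methylbut-3-en-2-yl)phenyl trifluoromethanesulfonate | C=CC(C)(C)c1c(OS(=O)(=O)C(F)(F)F)cc(OCOC)cc1OCOC
F3 | step 4 | ethyl N-[3,5-bis(methoxymethoxy)-2-(2-methylbut-3-en-2-yl)phenoxy]ethanimidate | CCOC(C)=NOc1cc(OCOC)cc(OCOC)c1C(C)(C)C=C
F4 | step 7 | 2-bromo-3,5-bis(methoxymethoxy)-6-(2-methylbut-3-en-2-yl)phenol | C=CC(C)(C)c1c(O)c(Br)c(OCOC)cc1OCOC
F5 | step 7 | 1-(7-hydroxy-2,2-dimethylchroman-5-yl)-2-[2-hydroxy-4,6-bis(methoxymethoxy)-3-(2-methylbut-3-en-2-yl)phenyl]ethan-1-one | C=CC(C)(C)c1c(O)c(CC(=O)c2cc(O)cc3OC(C)(C)CCc23)c(OCOC)cc1OCOC
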